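**Strategy.** The cycloheptane ring is made by one-carbon ring expansion: its quaternary carbon C(CH3)(CH2O) is inserted last between a ring ketone and the adjacent cyclobutane CH. The precursor is a doubly bridged cyclobutane (two bicyclo[3.1.1]heptanes sharing the four-membered ring): one bridge is the finished enone, the other a six-membered β-acyloxy ketone. Its ester, a 2-diazopropanoate on the oxygen of the CH–O carbon beside the methyl-bearing cyclobutane carbon, attacks the ketone under Lewis acid; the cyclobutane CH then migrates with loss of N2. One operation gives the seven-membered ring, the quaternary stereocentre and, through the tether, its cis relationship to that oxygen. The tricycle comes from a quinone Diels–Alder adduct.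

Key step: step 10

Remark (labels used in names): seven-membered ring C1 (quaternary, CH3 and CH2O), C2 (cyclobutane CH), C3 (cyclobutane CH α to the ketone), C4 (cyclobutane C–CH3), C5 (CH–O), C6 (CH2), C7 (CH–O); enone bridge C8 (C=O), C9 (=CH), C10 (=C–CH3); C11 is the fourth cyclobutane CH.

Remark (assumption): the (R)-configured oxazaborolidinium catalyst is assumed to give the drawn enantiomer of 4 by analogy with its quinone selection model; if the sense is opposite, the (S)-catalyst is used with nothing else changed.

**Step 1**
Reactants: 1 (E)-pent-3-en-2-one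
Product: 2 (E)-2-(tert-butyldimethylsilyloxy)penta-1,3-diene
Conditions: LiN(iPr)2, THF, −78 °C; tBuMe2SiCl, DMPU, −78 → 0 °C
Reagents that add atoms: tert-butyldimethylsilyl chloride, CC(C)(C)[Si](C)(C)Cl
Why: Kinetic enolisation at the methyl group followed by O-silylation is the standard silyl dienol ether synthesis and leaves the E alkene untouched.

**Step 2**
Reactants: 2 (E)-2-(tert-butyldimethylsilyloxy)penta-1,3-diene; 3 2-methoxy-5-methyl-1,4-benzoquinone
Product: 4 cis-fused Diels–Alder adduct
Conditions: (R)-oxazaborolidinium triflimide [B-o-tolyl oxazaborolidine from (R)-α,α-diphenylprolinol, activated with HN(SO2CF3)2] (20 mol %), CH2Cl2, −78 °C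
Reagents that add atoms: none
Why: Catalytic enantioselective quinone Diels–Alder reaction in which the nucleophilic CH2 terminus of the diene should bond to the methyl-bearing quinone carbon (the methoxy-substituted C=C is deactivated), the suprafacial endo addition giving the cis ring fusion and the catalyst setting quaternary C4 and C11.

**Step 3**
Reactants: 4 cis-fused Diels–Alder adduct
Product: 5 concave 1,4-diol
Conditions: iBu2AlH (3 equiv), CH2Cl2, −78 °C; aq. KNaC4H4O6
Reagents that add atoms: none
Why: 1,2-Reduction of both ring B carbonyls by hydride from the convex face of the cis-fused bicycle (anti to ring A) should place both hydroxyls on the concave face, which fixes C5; the two enol ethers are inert.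

**Step 4**
Reactants: 5 concave 1,4-diol
Product: 6 enone diol
Conditions: Pd(OAc)2 (1.2 equiv), NaHCO3, MeCN, 40 °C
Reagents that add atoms: none
Why: Saegusa–Ito oxidation, in which the palladium enolate at C9 can β-eliminate only toward C10, gives the 3-methylcyclohexenone and erases the C10 stereocentre.

**Step 5**
Reactants: 6 enone diol
Product: 7 inverted C2 chloride
Conditions: PPh3, Cl3CC(O)CCl3, 2,6-lutidine, CH2Cl2, −30 → 0 °C
Reagents that add atoms: hexachloroacetone, ClC(Cl)(Cl)C(=O)C(Cl)(Cl)Cl
Why: Appel-type chlorination (hexachloroacetone variant, little allylic transposition) should take only the less hindered C2 hydroxyl (C5–OH is neopentylic) and invert it, so that the leaving group lies on the face opposite to C3.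

**Step 6**
Reactants: 7 inverted C2 chloride
Product: 10 tricyclic enol ether alcohol, via trimethylsilyl ether of the chloride 8 (not isolated), via trimethylsilyl ether of the tricycle 9 (not isolated)
Conditions: Me3SiCl (1.05 equiv), Et3N, THF, 0 °C; KN(SiMe3)2 (2.2 equiv), −78 → 0 °C; K2CO3, MeOH, 0 °C
Reagents that add atoms: none
Why: After transient silylation of C5–OH (which would otherwise bridge to C2), kinetic α'-deprotonation of the enone at C3 and 4-exo-tet SN2 displacement of the allylic chloride (intramolecular ketone enolate alkylation, as used for pinane cyclobutanes) should close the C2–C3 bond with inversion at C2, C3 being set by the ring constraint.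

**Step 7**
Reactants: 10 tricyclic enol ether alcohol; 11 N-Boc-L-alanine
Product: 12 C5 N-Boc-alaninate
Conditions: DCC, DMAP (cat.), CH2Cl2, 0 °C → rt
Reagents that add atoms: none
Why: Steglich esterification acylates the hindered secondary alcohol under conditions mild enough for the enol ether and installs the atoms of the future tether.

**Step 8**
Reactants: 12 C5 N-Boc-alaninate
Product: 13 amino ester hydrochloride of the C7 ketone
Conditions: HCl (4 M in dioxane), H2O (5 equiv), 0 °C → rt
Reagents that add atoms: water, O; hydrogen chloride, Cl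
Why: Aqueous acid C-protonates the enol ether at C6 (hydrolysis to the C7 ketone, a β-acyloxy ketone that is stable to acid) and cleaves the Boc carbamate, the amine being kept as its salt.

**Step 9**
Reactants: 13 amino ester hydrochloride of the C7 ketone
Product: 14 C5 2-diazopropanoate
Conditions: isoamyl nitrite, NaOAc, AcOH (cat.), CHCl3, 50 °C
Reagents that add atoms: isoamyl nitrite, CC(C)CCON=O
Why: Diazotisation of an α-amino ester with an alkyl nitrite (the diazonium ion loses its acidic α-proton) gives the α-diazo ester under weakly acidic conditions that avoid base-induced β-elimination of the acyloxy group.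

**Step 10**
Reactants: 14 C5 2-diazopropanoate
Product: 16 bridged keto lactone, via diazonium alkoxide 15 (not isolated)
Conditions: Sc(OTf)3 (10 mol %), CH2Cl2 (0.01 M), −20 °C → rt
Reagents that add atoms: none
Why: Sc(OTf)3 activates the C7 ketone, the nucleophilic diazo carbon adds to it (6-exo-trig closure of the δ-lactone ring, possible only on the ketone face that carries the C5 oxygen) to give diazonium alkoxide 15, and the C7–C2 bond antiperiplanar to C–N2 then shifts to the diazonium carbon with loss of N2, which expands the six-membered carbocycle to the cycloheptanone. The closest known type is the Lewis acid-promoted ring expansion of cycloalkanones with α-alkyl α-diazo esters (Büchner–Curtius–Schlotterbeck or Roskamp-type homologation), here in its intramolecular, ester-tethered form. The new quaternary stereocentre C1 is controlled by the tether: the ester carbon must stay cis to C5–O in the bridged lactone, so the carbon that becomes CH2O and the C5 oxygen end on the same face and the methyl on the other, while C2 migrates with retention. The step needs migration of C2 and not of C6, and this is its main risk, because untethered diazo ester insertions usually move the less substituted carbon. In its favour, C2 is the more substituted carbon, C6 is deactivated by the acyloxy-bearing C5 next to it, and the inward hydrogen on C3 should twist the forming lactone so that the position beside the scandium alkoxide, which the small diazonium group prefers, is the one anti to C7–C2. Acidic conditions avoid the β-elimination that bases would cause.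

**Step 11**
Reactants: 16 bridged keto lactone
Product: 17 tetraol
Conditions: LiAlH4 (6 equiv), THF, −78 → 0 °C; Na2SO4·10H2O
Reagents that add atoms: none
Why: LiAlH4 should reduce the C7 ketone first, hydride arriving from the side of the hydrogen-free lactone bridge so that C7–OH is trans to the C1 carboxyl carbon, then open the lactone to C1–CH2OH and C5–OH, the enone being reduced 1,2 to the allylic alcohol in the same pot.

**Step 12**
Reactants: 17 tetraol
Product: 18 triol enone
Conditions: MnO2 (excess), CH2Cl2, rt
Reagents that add atoms: none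
Why: MnO2 oxidises only the allylic (verbenol-type) alcohol back to the enone and leaves the three saturated alcohols untouched.

**Step 13**
Reactants: 18 triol enone; 19 angelic acid
Product: 20 C1–CH2O mono-angelate
Conditions: 19 (1.1 equiv), 2,4,6-trichlorobenzoyl chloride (1.1 equiv), Et3N, toluene, rt; then 18, 40 °C
Reagents that add atoms: none
Why: Yamaguchi-type esterification through the angelic 2,4,6-trichlorobenzoic mixed anhydride without DMAP keeps the Z geometry, and with one equivalent at moderate temperature the only primary hydroxyl should react well before the two neopentylic secondary ones.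

**Step 14**
Reactants: 20 C1–CH2O mono-angelate; 19 angelic acid
Product: 21 C1–CH2O, C5–O bis-angelate
Conditions: 19 (1.3 equiv), 2,4,6-trichlorobenzoyl chloride (1.3 equiv), Et3N, toluene, rt; then 20, 60 °C
Reagents that add atoms: none
Why: The same DMAP-free mixed anhydride esterification should take C5–OH before C7–OH, because C5 lies beside the cyclobutane carbon C4 whose ring bonds are pinned back (this hydroxyl was already acylated under mild Steglich conditions in step 7), whereas C7 is flanked by the fully substituted C1 that now carries the CH2O angelate.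

**Step 15**
Reactants: 21 C1–CH2O, C5–O bis-angelate; 19 angelic acid
Product: 22 CNP0266467.1
Conditions: 19 (4 equiv), 2,4,6-trichlorobenzoyl chloride (4 equiv), Et3N, toluene, rt; then 21, 80 °C
Reagents that add atoms: none
Why: Excess mixed anhydride at 80 °C without a nucleophilic catalyst should force the Yamaguchi-type acylation of the last, most hindered hydroxyl at C7 while every angelate stays Z.

**Compound list**

1 | (E)-pent-3-en-2-one | C/C=C/C(C)=O | starting material
2 | (E)-2-(tert-butyldimethylsilyloxy)penta-1,3-diene | C/C=C/C(=C)O[Si](C)(C)C(C)(C)C | intermediate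
3 | 2-methoxy-5-methyl-1,4-benzoquinone | COC1=CC(=O)C(C)=CC1=O | starting material
4 | cis-fused 6-(tert-butyldimethylsilyloxy)-2-methoxy-4a,8-dimethyl-4a,5,8,8a-tetrahydronaphthalene-1,4-dione; 4a-CH3 (C4) cis to 8a-H (C11), 8-CH3 trans to 8a-H | C[C@@H]1C=C(O[Si](C)(C)C(C)(C)C)C[C@]2(C)C(=O)C=C(OC)C(=O)[C@H]12 | intermediate
5 | 1,4-diol of 4, both hydroxyls (at C2 and C5) on the concave face, trans to 8a-H and 4a-CH3 | C[C@@H]1C=C(O[Si](C)(C)C(C)(C)C)C[C@]2(C)[C@H](O)C=C(OC)[C@H](O)[C@H]12 | intermediate
6 | enone diol: ring A is the 3-methylcyclohex-2-enone (C8=O, C9=C10–CH3), ring B as in 5 | CC1=CC(=O)C[C@]2(C)[C@H](O)C=C(OC)[C@H](O)[C@H]12 | intermediate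
7 | C2 chloride with inverted C2 (Cl cis to H-11 and to the C4 methyl), C5–OH free | CC1=CC(=O)C[C@]2(C)[C@H](O)C=C(OC)[C@@H](Cl)[C@H]12 | intermediate
8 | C5 trimethylsilyl ether of 7 | CC1=CC(=O)C[C@]2(C)[C@H](O[Si](C)(C)C)C=C(OC)[C@@H](Cl)[C@H]12 | intermediate (not isolated)
9 | C5 trimethylsilyl ether of 10 | COC=1[C@@H]2[C@H]3C(=O)C=C(C)[C@@H]2[C@@]3(C)[C@H](O[Si](C)(C)C)C=1 | intermediate (not isolated)
10 | tricyclic enol ether alcohol: cyclobutane C2–C3–C4–C11 bridged by C3–C8(=O)–C9=C10(CH3)–C11 on one face and by C2–C7(OCH3)=C6–C5H(OH)–C4 on the other; C5–OH on the side of C3 | COC=1[C@@H]2[C@H]3C(=O)C=C(C)[C@@H]2[C@@]3(C)[C@H](O)C=1 | intermediate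
11 | N-(tert-butoxycarbonyl)-L-alanine | C[C@H](NC(=O)OC(C)(C)C)C(=O)O | starting material
12 | ester of 10 at C5–O with N-Boc-L-alanine | COC=1[C@@H]2[C@H]3C(=O)C=C(C)[C@@H]2[C@@]3(C)[C@H](OC(=O)[C@H](C)NC(=O)OC(C)(C)C)C=1 | intermediate
13 | L-alaninate hydrochloride of the tricyclic dione (C7 ketone, C8 enone, ester at C5–O) | O=C1[C@@H]2[C@H]3C(=O)C=C(C)[C@@H]2[C@@]3(C)[C@H](OC(=O)[C@H](C)[NH3+])C1.[Cl-] | intermediate
14 | C5 2-diazopropanoate of the tricyclic dione | O=C1[C@@H]2[C@H]3C(=O)C=C(C)[C@@H]2[C@@]3(C)[C@H](OC(=O)C(C)=[N+]=[N-])C1 | intermediate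
15 | scandium-bound diazonium alkoxide (drawn as the zwitterion): new C1–C7 bond on the face of C7 that carries C5–O, lactone ring C1–C(=O)–O–C5–C6–C7, N2 on C1 anti to C7–C2 | [O-][C@@]12[C@@H]3[C@H]4C(=O)C=C(C)[C@@H]3[C@@]4(C)[C@@H](C1)OC(=O)[C@@]2(C)[N+]#N | intermediate (not isolated)
16 | bridged keto lactone: cycloheptanone (C7=O) with C1(CH3) between C2 and C7, C1 carboxyl lactonised to C5–O (cis), enone intact | O=C4[C@]1(C)[C@@H]2[C@H]3C(=O)C=C(C)[C@@H]2[C@@]3(C)[C@H](O4)CC1=O | intermediate
17 | tetraol: C1–CH2OH, C5–OH, C7–OH (trans to CH2OH and to C5–OH), allylic C8–OH (expected on the side of C4; this centre is of no consequence) | OC[C@]1(C)[C@@H]2[C@H]3[C@H](O)C=C(C)[C@@H]2[C@@]3(C)[C@H](O)C[C@H]1O | intermediate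
18 | triol enone (C8=O restored) | OC[C@]1(C)[C@@H]2[C@H]3C(=O)C=C(C)[C@@H]2[C@@]3(C)[C@H](O)C[C@H]1O | intermediate
19 | angelic acid, (Z)-2-methylbut-2-enoic acid | C/C=C(/C)C(=O)O | starting material
20 | mono-angelate of 18 at the primary C1–CH2O; C5–OH and C7–OH free | C/C=C(/C)C(=O)OC[C@]1(C)[C@@H]2[C@H]3C(=O)C=C(C)[C@@H]2[C@@]3(C)[C@H](O)C[C@H]1O | intermediate
21 | bis-angelate of 18 at C1–CH2O and C5–O; C7–OH free | C/C=C(/C)C(=O)OC[C@]1(C)[C@@H]2[C@H]3C(=O)C=C(C)[C@@H]2[C@@]3(C)[C@H](OC(=O)/C(C)=C\C)C[C@H]1O | intermediate
22 | CNP0266467.1, tris-angelate of 18 | C/C=C(/C)C(=O)OC[C@]1(C)[C@@H]2[C@H]3C(=O)C=C(C)[C@@H]2[C@@]3(C)[C@H](OC(=O)/C(C)=C\C)C[C@H]1OC(=O)/C(C)=C\C | target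

**Totals.** 15 steps; longest linear sequence 15 steps (from 1; 3 and 11 enter at steps 2 and 7, and 19 enters at steps 13, 14 and 15).

**Steps most likely to fail**

1. Step 10. The 1,2-shift may move the methylene carbon C6 instead of the cyclobutane carbon C2, or the strained lactone closure may be so slow that the diazo ester decomposes. The fallback is a stepwise epoxy alcohol semipinacol rearrangement with electronic control of migration, setting out from 10 and returning at 17. iBu2AlH reduces the enone to the allylic diol F1, and tBuMe2SiOTf with 2,6-lutidine gives the bis-silyl ether F2. Aqueous oxalic acid in THF unmasks the C7 ketone F3. 2-Propenylmagnesium bromide with CeCl3 should add from the face opposite to the C5 silyloxy group to give the tertiary allylic alcohol F4. VO(acac)2 with tBuOOH should give the epoxy alcohol F5 by hydroxyl-directed epoxidation, with the alkene methyl eclipsing the smaller C6. BF3·OEt2 at −78 °C triggers the semipinacol shift of the more substituted C2, anti to the epoxide C–O bond, to the hydroxymethyl ketone F6. Me4NBH(OAc)3 delivers hydride from the hydroxymethyl group to give the diol F7, and Bu4NF removes both silyl groups to give 17.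

2. Step 6. The four-membered ring may close more slowly than the enolate equilibrates to the extended dienolate, which would eliminate HCl. The fallback uses palladium allyl chemistry with net retention instead of SN2 on an inverted halide, setting out from 6 and returning at 10. Methyl chloroformate with pyridine at −20 °C acylates the less hindered C2 hydroxyl to the carbonate F8, and Me3SiCl with Et3N gives its C5 silyl ether F9. LiN(SiMe3)2 forms the C3 enolate, and Pd2(dba)3 with PPh3 ionises the carbonate anti. The enolate should attack the allyl terminus C2, remote from the C5 oxygen and anti to palladium, to give 9; methanolysis with K2CO3 gives 10.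

3. Step 15. Acylation of the neopentylic C7 hydroxyl beside quaternary C1 may stall, or forcing may isomerise angelate to tiglate. The fallback builds the last Z alkene after acylation, setting out from 21 and returning at 22. DCC and DMAP with 2-[bis(2,2,2-trifluoroethoxy)phosphoryl]propanoic acid give the C7 phosphonopropanoate F10. Still–Gennari olefination with acetaldehyde (KN(SiMe3)2, 18-crown-6, THF, −78 °C) should then form the Z-trisubstituted alkene of 22.

**Further compounds**

F1 | step 10 | allylic diol (C8–OH, C5–OH) of the tricyclic enol ether | COC=1[C@@H]2[C@H]3[C@H](O)C=C(C)[C@@H]2[C@@]3(C)[C@H](O)C=1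
F2 | step 10 | bis(tert-butyldimethylsilyl) ether of F1 | COC=1[C@@H]2[C@H]3[C@H](O[Si](C)(C)C(C)(C)C)C=C(C)[C@@H]2[C@@]3(C)[C@H](O[Si](C)(C)C(C)(C)C)C=1
F3 | step 10 | C7 ketone with C5 and C8 silyl ethers | O=C1[C@@H]2[C@H]3[C@H](O[Si](C)(C)C(C)(C)C)C=C(C)[C@@H]2[C@@]3(C)[C@H](O[Si](C)(C)C(C)(C)C)C1
F4 | step 10 | C7 tertiary alcohol bearing 2-propenyl trans to the C5 silyloxy group | C=C(C)[C@@]1(O)[C@@H]2[C@H]3[C@H](O[Si](C)(C)C(C)(C)C)C=C(C)[C@@H]2[C@@]3(C)[C@H](O[Si](C)(C)C(C)(C)C)C1
F5 | step 10 | epoxy alcohol (2-methyloxiran-2-yl on C7) | C[C@@]1(CO1)[C@@]2(O)[C@@H]3[C@H]4[C@H](O[Si](C)(C)C(C)(C)C)C=C(C)[C@@H]3[C@@]4(C)[C@H](O[Si](C)(C)C(C)(C)C)C2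
F6 | step 10 | ring-expanded C1 hydroxymethyl C7 ketone, bis-silyl ether | OC[C@]1(C)[C@@H]2[C@H]3[C@H](O[Si](C)(C)C(C)(C)C)C=C(C)[C@@H]2[C@@]3(C)[C@H](O[Si](C)(C)C(C)(C)C)CC1=O
F7 | step 10 | C1 hydroxymethyl C7 alcohol, bis-silyl ether | OC[C@]1(C)[C@@H]2[C@H]3[C@H](O[Si](C)(C)C(C)(C)C)C=C(C)[C@@H]2[C@@]3(C)[C@H](O[Si](C)(C)C(C)(C)C)C[C@H]1O
F8 | step 6 | C2 methyl carbonate of enone diol 6 | CC1=CC(=O)C[C@]2(C)[C@H](O)C=C(OC)[C@H](OC(=O)OC)[C@H]12
F9 | step 6 | C5 trimethylsilyl ether of F8 | CC1=CC(=O)C[C@]2(C)[C@H](O[Si](C)(C)C)C=C(OC)[C@H](OC(=O)OC)[C@H]12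
F10 | step 15 | C7 2-[bis(2,2,2-trifluoroethoxy)phosphoryl]propanoate of 21 | C/C=C(/C)C(=O)OC[C@]1(C)[C@@H]2[C@H]3C(=O)C=C(C)[C@@H]2[C@@]3(C)[C@H](OC(=O)/C(C)=C\C)C[C@H]1OC(=O)C(C)P(=O)(OCC(F)(F)F)OCC(F)(F)F
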